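## Retrosynthetic overview

- The (13E)-enoic acid comes from a Horner–Wadsworth–Emmons reaction on an 8α-hydroxy methyl ketone; the C18 acetate is put on last, and a C3 hydroxyl that only relays chirality is removed by Barton–McCombie deoxygenation.
- Key disconnection C4–C5 (with C10–C9 and C8–O in the same cascade): a polarity-reversed a2 (enolonium-type) synthon. The Sharpless epoxide turns C4, a donor alkene carbon and the α-carbon of the C18 oxygen function, into the acceptor that the donor alkene carbon C5 attacks.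
- Ring order: ring A (C4–C5), then ring B (C10–C9), then a transient pyran (C8–O–C13) by capture of the C8 cation by the ketone oxygen; the pyran is opened on work-up.
- The acyclic (E,E,E)-epoxy dienone comes from (5E,9E)-farnesylacetone by ω-allylic oxidation, asymmetric epoxidation and silylation.

Assumption: geometrically pure (5E,9E)-farnesylacetone is taken as purchasable; bicyclic compounds carry labdane numbering (C18 = 4α-CH2O, C19 = 4β-CH3, C17 = 8β-CH3, C20 = 10β-CH3; 5α-H, 9α-H).

## Route

Step 1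
Reactants: 1 (5E,9E)-farnesylacetone
Product: 2 (5E,9E,13E)-15-hydroxy-6,10,14-trimethylpentadeca-5,9,13-trien-2-one
Conditions: SeO2 (0.1 equiv), t-BuOOH (3 equiv), salicylic acid (0.1 equiv), CH2Cl2, 0 °C → rt; stop near half conversion and recycle 1
Reagents that add atoms: tert-butyl hydroperoxide, CC(C)(C)OO
Why: Sharpless–Umbreit catalytic SeO2 allylic oxidation (ene reaction then [2,3]-sigmatropic shift) attacks the most accessible terminal isopropylidene and oxidises the methyl trans to the chain, so the (E)-allylic alcohol that later fixes C4 is formed and the ketone is untouched.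

Step 2
Reactants: 2 (5E,9E,13E)-15-hydroxy-6,10,14-trimethylpentadeca-5,9,13-trien-2-one
Product: 3 (5E,9E)-12-[(2S,3S)-3-(hydroxymethyl)-3-methyloxiran-2-yl]-6,10-dimethyldodeca-5,9-dien-2-one
Conditions: Ti(OiPr)4 (0.1 equiv), L-(+)-diethyl tartrate (0.12 equiv), t-BuOOH (2 equiv), 4 Å molecular sieves, CH2Cl2, −20 °C
Reagents that add atoms: tert-butyl hydroperoxide, CC(C)(C)OO
Why: Sharpless asymmetric epoxidation touches only the allylic-alcohol alkene, and the L-(+)-tartrate catalyst delivers oxygen to the face that gives the (2S,3S)-epoxide, which sets the future C3 and C4 centres.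

Step 3
Reactants: 3 (5E,9E)-12-[(2S,3S)-3-(hydroxymethyl)-3-methyloxiran-2-yl]-6,10-dimethyldodeca-5,9-dien-2-one
Product: 4 (5E,9E)-12-[(2S,3S)-3-[(tert-butyldiphenylsilyl)oxymethyl]-3-methyloxiran-2-yl]-6,10-dimethyldodeca-5,9-dien-2-one
Conditions: TBDPSCl (1.2 equiv), imidazole (2 equiv), CH2Cl2, 0 °C → rt
Reagents that add atoms: tert-butyl(chloro)diphenylsilane, CC(C)(C)[Si](Cl)(c1ccccc1)c1ccccc1
Why: Silylation of the primary alcohol gives a bulky, non-participating ether (an ester here could open the epoxide through an acyloxonium ion) and creates no stereocentre.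

Step 4
Reactants: 4 (5E,9E)-12-[(2S,3S)-3-[(tert-butyldiphenylsilyl)oxymethyl]-3-methyloxiran-2-yl]-6,10-dimethyldodeca-5,9-dien-2-one
Product: 6 (3S,4R,5R,8R,9R,10S)-18-(tert-butyldiphenylsilyloxy)-3β,8α-dihydroxy-14,15-dinorlabdan-13-one, via tricyclic enol ether 5 (not isolated)
Conditions: MeAlCl2 (2.5 equiv), CH2Cl2, −78 °C; then 1 M HCl, THF, 0 °C → rt
Reagents that add atoms: water, O
Why: Epoxide-initiated cation–olefin bicyclization (van Tamelen/Corey type) in which the glycidyl epoxide acts as an a2 (enolonium-type) synthon, so that C4 accepts the donor alkene carbon C5 and a chair–chair cascade forms C4–C5, C10–C9 and C8–O: anti opening with inversion at C4 places the E-CH2OSi group equatorial (4α) and CH3 axial, the E-alkenes give the trans ring fusion with 5α-H, 10β-CH3 and a 9β side chain, the C13 carbonyl oxygen captures the C8 cation from the equatorial α face, the absolute sense comes from the (2S,3S)-epoxide, and aqueous acid opens enol ether 5 to hydroxy ketone 6.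

Step 5
Reactants: 6 (3S,4R,5R,8R,9R,10S)-18-(tert-butyldiphenylsilyloxy)-3β,8α-dihydroxy-14,15-dinorlabdan-13-one
Product: 7 O-[18-(tert-butyldiphenylsilyloxy)-8α-hydroxy-13-oxo-14,15-dinorlabdan-3β-yl] O-phenyl thiocarbonate
Conditions: PhOC(S)Cl (1.5 equiv), DMAP (2 equiv), MeCN, rt
Reagents that add atoms: O-phenyl chlorothionoformate, ClC(=S)Oc1ccccc1
Why: Thioacylation (first half of the Barton–McCombie sequence) occurs only at the secondary 3β-hydroxyl because the tertiary 8α-hydroxyl is too hindered to acylate, and no stereocentre changes.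

Step 6
Reactants: 7 O-[18-(tert-butyldiphenylsilyloxy)-8α-hydroxy-13-oxo-14,15-dinorlabdan-3β-yl] O-phenyl thiocarbonate
Product: 8 (4R,5R,8R,9R,10S)-18-(tert-butyldiphenylsilyloxy)-8α-hydroxy-14,15-dinorlabdan-13-one
Conditions: Bu3SnH (2 equiv), AIBN (0.2 equiv), toluene, 110 °C
Reagents that add atoms: none
Why: Barton–McCombie radical deoxygenation replaces the C3 oxygen by hydrogen through a secondary radical that does not rearrange, which deletes the C3 centre after it has relayed chirality and leaves the ketone, silyl ether and tertiary alcohol intact.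

Step 7
Reactants: 8 (4R,5R,8R,9R,10S)-18-(tert-butyldiphenylsilyloxy)-8α-hydroxy-14,15-dinorlabdan-13-one
Product: 9 ethyl (13E)-18-(tert-butyldiphenylsilyloxy)-8α-hydroxylabd-13-en-15-oate
Conditions: (EtO)2P(O)CH2CO2Et (3 equiv), NaH (4 equiv), THF, 0 °C → 65 °C; chromatographic removal of the minor (13Z)-ester
Reagents that add atoms: triethyl phosphonoacetate, CCOC(=O)CP(=O)(OCC)OCC
Why: Horner–Wadsworth–Emmons olefination of the methyl ketone (open form of the hemiketal) gives mainly the (E)-β-methyl enoate, with the chain trans to the ester for steric reasons, and creates no stereocentre.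

Step 8
Reactants: 9 ethyl (13E)-18-(tert-butyldiphenylsilyloxy)-8α-hydroxylabd-13-en-15-oate
Product: 11 (13E)-8α,18-dihydroxylabd-13-en-15-oic acid, via diol ethyl ester 10 (not isolated)
Conditions: TBAF (1.5 equiv), THF, rt; then LiOH (5 equiv), MeOH/H2O, 50 °C; 1 M HCl to pH 3
Reagents that add atoms: lithium hydroxide, [Li+].[OH-]
Why: Fluoride desilylation followed in the same flask by saponification of the hindered enoate frees the primary alcohol and the acid without touching the tertiary alcohol or the alkene geometry.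

Step 9
Reactants: 11 (13E)-8α,18-dihydroxylabd-13-en-15-oic acid
Product: 12 (4R,5R,8R,9R,10S,13E)-18-acetoxy-8α-hydroxylabd-13-en-15-oic acid (CNP0077667.1)
Conditions: Ac2O (1.5 equiv), pyridine, 0 °C → rt; aqueous work-up
Reagents that add atoms: acetic anhydride, CC(=O)OC(C)=O
Why: Acetylation with acetic anhydride in pyridine takes the primary C18 hydroxyl only, since the tertiary 8α-hydroxyl does not acylate under these conditions and the carboxylic acid is returned after the aqueous work-up.

## Compound list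

1 | (5E,9E)-6,10,14-trimethylpentadeca-5,9,13-trien-2-one (farnesylacetone) | CC(=O)CC/C=C(\C)CC/C=C(\C)CCC=C(C)C | starting material
2 | (5E,9E,13E)-15-hydroxy-6,10,14-trimethylpentadeca-5,9,13-trien-2-one | CC(=O)CC/C=C(\C)CC/C=C(\C)CC/C=C(\C)CO | intermediate
3 | (5E,9E)-12-[(2S,3S)-3-(hydroxymethyl)-3-methyloxiran-2-yl]-6,10-dimethyldodeca-5,9-dien-2-one | CC(=O)CC/C=C(\C)CC/C=C(\C)CC[C@@H]1O[C@@]1(C)CO | intermediate
4 | (5E,9E)-12-[(2S,3S)-3-[(tert-butyldiphenylsilyl)oxymethyl]-3-methyloxiran-2-yl]-6,10-dimethyldodeca-5,9-dien-2-one | CC(=O)CC/C=C(\C)CC/C=C(\C)CC[C@@H]1O[C@@]1(C)CO[Si](c1ccccc1)(c1ccccc1)C(C)(C)C | intermediate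
5 | 18-(tert-butyldiphenylsilyloxy)-8α,13-epoxy-14,15-dinorlabd-12-en-3β-ol (tricyclic enol ether) | CC(C)(C)[Si](c1ccccc1)(c1ccccc1)OC[C@]1(C)[C@@H](O)CC[C@]2(C)[C@H]3CC=C(C)O[C@]3(C)CC[C@@H]12 | intermediate (not isolated)
6 | (3S,4R,5R,8R,9R,10S)-18-(tert-butyldiphenylsilyloxy)-3β,8α-dihydroxy-14,15-dinorlabdan-13-one | CC(C)(C)[Si](c1ccccc1)(c1ccccc1)OC[C@]1(C)[C@@H](O)CC[C@]2(C)[C@@H](CCC(C)=O)[C@](C)(O)CC[C@@H]12 | intermediate
7 | O-[18-(tert-butyldiphenylsilyloxy)-8α-hydroxy-13-oxo-14,15-dinorlabdan-3β-yl] O-phenyl thiocarbonate | CC(C)(C)[Si](c1ccccc1)(c1ccccc1)OC[C@]1(C)[C@@H](OC(=S)Oc3ccccc3)CC[C@]2(C)[C@@H](CCC(C)=O)[C@](C)(O)CC[C@@H]12 | intermediate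
8 | (4R,5R,8R,9R,10S)-18-(tert-butyldiphenylsilyloxy)-8α-hydroxy-14,15-dinorlabdan-13-one | CC(C)(C)[Si](c1ccccc1)(c1ccccc1)OC[C@]1(C)CCC[C@]2(C)[C@@H](CCC(C)=O)[C@](C)(O)CC[C@@H]12 | intermediate
9 | ethyl (13E)-18-(tert-butyldiphenylsilyloxy)-8α-hydroxylabd-13-en-15-oate | CC(C)(C)[Si](c1ccccc1)(c1ccccc1)OC[C@]1(C)CCC[C@]2(C)[C@@H](CC/C(C)=C/C(=O)OCC)[C@](C)(O)CC[C@@H]12 | intermediate
10 | ethyl (13E)-8α,18-dihydroxylabd-13-en-15-oate | OC[C@]1(C)CCC[C@]2(C)[C@@H](CC/C(C)=C/C(=O)OCC)[C@](C)(O)CC[C@@H]12 | intermediate (not isolated)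
11 | (13E)-8α,18-dihydroxylabd-13-en-15-oic acid | OC[C@]1(C)CCC[C@]2(C)[C@@H](CC/C(C)=C/C(=O)O)[C@](C)(O)CC[C@@H]12 | intermediate
12 | (4R,5R,8R,9R,10S,13E)-18-acetoxy-8α-hydroxylabd-13-en-15-oic acid | CC(=O)OC[C@]1(C)CCC[C@]2(C)[C@@H](CC/C(C)=C/C(=O)O)[C@](C)(O)CC[C@@H]12 | target

## Step count and risks

Total step count: 9. Longest linear sequence: 9 steps (fully linear from 1).

Steps most likely to fail:

Step 4 (bicyclization). The β-silyloxy group slows ionisation at C4, ring A may contract through attack at C3, and the C8 cation may lose a proton instead of being captured by the ketone. The fallback sets out from 4 and comes back at 6, and it swaps the cationic cascade for a radical one. Trivalent titanium (Cp2TiCl made in the flask from Cp2TiCl2 and Mn dust, THF, rt) opens the epoxide homolytically to the C4 radical, which closes rings A and B and ends by loss of a β-hydrogen as the exocyclic alkene 18-(tert-butyldiphenylsilyloxy)-3β-hydroxy-14,15-dinorlabd-8(17)-en-13-one F1. Mukaiyama hydration (Co(acac)2, PhSiH3, O2, i-PrOH) then puts the tertiary hydroxyl on C8 from the open equatorial face and returns 6. In this variant C4 is set by the equatorial preference of the silyloxymethyl group and not by the alkene geometry, so a 4-epimer may have to be separated.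

Step 5 (thioacylation of the neopentylic 3β-hydroxyl, the entry to the deoxygenation). The fallback sets out from 5 and comes back at 8, and it removes the oxygen by elimination and reduction instead of a radical. Step 4 is stopped with a NaHCO3 work-up so that 5 is isolated with its tertiary oxygen masked in the pyran. Burgess reagent (benzene, 50 °C) dehydrates by syn-elimination toward C2 (C4 is quaternary) to 18-(tert-butyldiphenylsilyloxy)-8α,13-epoxy-14,15-dinorlabda-2,12-diene F2. Diimide (2-nitrobenzenesulfonohydrazide, Et3N, CH2Cl2, rt) saturates only the disubstituted ring alkene to give 18-(tert-butyldiphenylsilyloxy)-8α,13-epoxy-14,15-dinorlabd-12-ene F3. Treatment with 1 M HCl in THF opens the enol ether and gives 8.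

Step 7 (olefination). The tertiary alkoxide and the hemiketal can slow the reaction, and the E/Z ratio may be modest. The fallback sets out from 8 and comes back at 9, and it builds the enoate by alkynylation and rearrangement. Lithium ethoxyacetylide (ethoxyacetylene, n-BuLi, THF, −78 °C, excess to cover the free 8-hydroxyl) adds to the C13 ketone to give (13RS)-18-(tert-butyldiphenylsilyloxy)-15-ethoxylabd-14-yne-8α,13-diol F4. A Meyer–Schuster rearrangement (Sc(OTf)3 cat., EtOH, CH2Cl2, rt) converts it into the (E)-ethyl enoate 9.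

## Further compounds

F1 | step 4 | 18-(tert-butyldiphenylsilyloxy)-3β-hydroxy-14,15-dinorlabd-8(17)-en-13-one | CC(C)(C)[Si](c1ccccc1)(c1ccccc1)OC[C@]1(C)[C@@H](O)CC[C@]2(C)[C@@H](CCC(C)=O)C(=C)CC[C@@H]12
F2 | step 5 | 18-(tert-butyldiphenylsilyloxy)-8α,13-epoxy-14,15-dinorlabda-2,12-diene | CC(C)(C)[Si](c1ccccc1)(c1ccccc1)OC[C@]1(C)C=CC[C@]2(C)[C@H]3CC=C(C)O[C@]3(C)CC[C@@H]12
F3 | step 5 | 18-(tert-butyldiphenylsilyloxy)-8α,13-epoxy-14,15-dinorlabd-12-ene | CC(C)(C)[Si](c1ccccc1)(c1ccccc1)OC[C@]1(C)CCC[C@]2(C)[C@H]3CC=C(C)O[C@]3(C)CC[C@@H]12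
F4 | step 7 | (13RS)-18-(tert-butyldiphenylsilyloxy)-15-ethoxylabd-14-yne-8α,13-diol | CC(C)(C)[Si](c1ccccc1)(c1ccccc1)OC[C@]1(C)CCC[C@]2(C)[C@@H](CCC(C)(O)C#COCC)[C@](C)(O)CC[C@@H]12
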